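## Numbering and assumption

Compounds are numbered 1–25 in the order they appear in the steps; the target is 25. Flavone numbering is used for all ring A intermediates (O1, C2, C3, C4, C4a, C5–C8, C8a; ring A = benzo ring, ring C = pyranone, ring B = 2-aryl group).

Assumption: the target has no stereocentre; the transient sp3 centres in 11, 13, 20, 21 and 22 are taken as racemic or as diastereomer mixtures and are drawn without configuration.

## Analysis of the target

Target 25 is a flavonol: a 2-aryl-3-hydroxychromen-4-one in which ring A (C4a, C5, C6, C7, C8, C8a) is fused to the pyranone ring C (O1, C2, C3, C4), with a 4-hydroxyphenyl ring B on C2. It has no stereocentre, so stereochemistry matters only in intermediates that are later flattened. The sensitive groups are the trisubstituted alkene of the prenyl group at C8 (it adds acid, cyclises onto a neighbouring free phenol and does not survive hydrogenolysis), the enolic 3-hydroxyl next to the C4 carbonyl, and the phenols at C5 and C4'. The difficulty lies in ring A: five of its six carbons are substituted, three of them carry oxygen in three different states (ring oxygen O1 at C8a, methyl ether at C7, free hydroxyl at C5), and the prenyl group must sit at C8 and not at the electronically similar C6. Prenylation, Claisen shifts or selective methylation on a preformed trioxygenated benzene must tell apart positions and oxygens that differ only slightly. The plan rests on the fact that C4a to C8a map onto two acyclic partners: a vinylketene supplies C8a (ketene carbon, its oxygen becoming O1), C6, C5 (with its methoxy) and C4a (with an ester as the future C4), and an ynol ether supplies C8 (prenyl) and C7 (methoxy), inserted between C8a and C6. Each of the three oxygens then comes from a different functional group, so they are differentiated from the start.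

## Retrosynthetic reasoning

**25 ⇐ 24 ⇐ 23 (protecting-group O–C bonds).** The last two operations are ether cleavages only. The acetal bonds at O3 and O4' are cut last, because at that stage no phenol is ortho to the prenyl group and mild acid is tolerated. The O–CH3 bond at C5 is cut one step earlier, where the C4 carbonyl can hold a chelating Lewis acid next to it and so distinguish it from the C7 methyl ether. This lets C5 and C7 travel as two methyl ethers through the whole route.

**23 ⇐ 20 (O1–C2).** Ring C is opened at its enol ether bond, which leads back to the 1,3-diketone 20 carrying a silylated phenol. Closing this bond is a cyclodehydration that needs no reagent able to attack the prenyl alkene. Forward, desilylation frees phenol 21, which adds to the aryl ketone (hemiketal 22) and then dehydrates.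

**20 ⇐ 15 + 18 (C3–C4).** The diketone is cut between C3 and C4, so that C4 is an ester carbon on ring A (15) and C3 is the α-carbon of ketone 18, which already holds ring B and the protected C3 oxygen and reacts as enolate 19. Cutting at C2–C3 instead would put the C3 oxygen on the ring A fragment and lose the match with what the annulation delivers. The silyl ether 15 goes back to phenol 14; it is there only so that the condensation does not meet a phenoxide.

**14 ⇐ 5 + 9 (C5–C6, C6–C7, C8–C8a, C4a–C8a).** Ring A is taken apart completely into diazo ketone 5 and ynol ether 9. No other cut places prenyl, two methoxy groups, the phenol and the ester in one operation with the positions fixed by bond polarity. Forward, the reaction must generate vinylketene 10 from 5, add it to 9 in the right orientation (11), and reorganise through 12 and 13 to the phenol.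

**5 ⇐ 3 ⇐ 2 ⇐ 1.** The diazoacetyl group is traced to a carboxylic acid (3, activated as 4) and a diazoalkane C1 unit. Acid 3 comes from diester 2 by hydrolysis of the ester that is not deactivated by the enol ether oxygen, and 2 from alkyne diester 1 by conjugate addition of the alcohol that supplies the C5 methoxy group. The anti addition sets the Z geometry, which keeps the remaining ester away from the ketene arm later on.

**9 ⇐ 6 + 7.** The ynol ether is cut at its propargylic C–C bond into the methoxyacetylide 8, generated from chloroacetal 6, and prenyl bromide 7.

**18 ⇐ 17 ⇐ 16.** Ketone 18 is the bis-acetal of diol 17, obtained from bromo ketone 16 by oxygen-for-bromine substitution.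

## Alternatives that were turned down

**Alternative 1:** The C4 carbonyl is inserted by a carbonylative ketone arylation, cutting C4a–C4 and C3–C4 at once. Forward, aryl iodide A2 undergoes oxidative addition to a zerovalent palladium catalyst carrying a wide-bite-angle diphosphine; carbonyl insertion gives an aroyl-palladium species, which acylates the softly enolised ketone 18 (magnesium halide, tertiary amine) to give diketone A1 without closing a ring.
- For: it is a three-component, convergent step under mild conditions, and the aroyl-palladium intermediate is a far better acylating agent than a di-ortho-substituted benzoate. On the C3–C4 bond this alternative is stronger than step 9 of the chosen route, and its step count is at least as good.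
- Against: A2 is itself a pentasubstituted benzene with the full ring A pattern. Making it means differentiating two nearly equivalent aromatic positions by directed metalation twice, with the doubly activated CH2 of the prenyl group as a competing acidic site. The iodide is flanked by two oxygen substituents, so direct arylation or reduction can compete with carbonyl insertion, and a toxic gas has to be handled.
- Comparison: the chosen strategy does not select among aromatic positions at all; the pattern follows from the polarity of two acyclic partners, and no transition metal is needed. The metalation chemistry of this alternative is kept as the fallback for the key step.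

**Alternative 2:** Ring A is folded onto a preformed pyranone, cutting C7–C8 and C5–C6. Forward, an excess of a lithium dialkylamide deprotonates the CH2 group on the pyranone A4 (future C8), an N-methoxy-N-methyl amide acetylates it, and the enolate of the new methyl ketone attacks the neighbouring ester; enolisation gives the 5,7-dihydroxyflavone A3.
- For: rings B and C are in place early, the prenyl position is fixed because it is part of the side chain, and the C5 hydroxyl emerges free, so no demethylation is needed. On that last point it is stronger than the chosen route.
- Against: A3 is a 5,7-diol, so the C7 methyl ether still has to be introduced selectively. The key step stacks three events on a substrate with several electrophilic sites (pyranone C2 and C6, ester) under excess strong base. After acetylation the most acidic position is the CH between ketone and pyranone, not the methyl group that must cyclise. A4, a fully substituted pyranone, has no short access.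
- Comparison: the chosen strategy delivers the C7 methyl ether and the prenyl group in the same step from simple precursors of three and one steps, and concentrates its risk in one neutral photochemical and thermal cascade.

**Alternative 3:** Ring C is closed at C3–C4 by a carbene-catalysed intramolecular crossed benzoin reaction. Forward, a triazolium-derived N-heterocyclic carbene with an amidine base converts the aryl aldehyde of A6 into its Breslow intermediate, which adds to the tethered α-aryloxy aldehyde and gives the trans dihydroflavonol A5 as a racemate.
- For: the conditions are mild and leave the prenyl group alone, and the C3 oxygen arrives as a free hydroxyl without a protecting group, which the chosen route cannot match.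
- Against: the step creates two stereocentres that the achiral target does not need, and a dehydrogenation must follow. The Breslow intermediate has to form at an electron-rich aldehyde with both ortho positions occupied. A6 contains an enolisable, elimination-prone α-aryloxy-α-aryl acetaldehyde and requires O-alkylation of a phenol flanked by two substituents. Ring A must again be made with its full pattern by aromatic substitution.
- Comparison: the chosen strategy keeps C2 and C3 at the final oxidation level throughout and solves the ring A problem, which this alternative leaves open.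

Key step: step 5

## Route

Step 1
Reactants: 1 dimethyl but-2-ynedioate (dimethyl acetylenedicarboxylate)
Product: 2 dimethyl (2Z)-2-methoxybut-2-enedioate
Conditions: MeOH (solvent), Et3N (5 mol %), 0 → 20 °C
Reagents that add atoms: methanol, CO
Why: Amine-catalysed conjugate addition of methanol to the ynoate; in the protic medium the vinyl anion is protonated anti to the incoming methoxy group, which should give mainly the Z isomer with the two esters trans (kinetic control, stopped when 1 is consumed to limit ketal formation and equilibration).

Step 2
Reactants: 2 dimethyl (2Z)-2-methoxybut-2-enedioate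
Product: 3 (2Z)-2,4-dimethoxy-4-oxobut-2-enoic acid
Conditions: LiOH·H2O (1.0 equiv), THF/H2O, 0 °C; then cold 1 M HCl to pH 2–3
Reagents that add atoms: lithium hydroxide, [Li+].[OH-]
Why: Site-selective saponification: the C4 ester is a vinylogous carbonate (β-methoxyacrylate) deactivated by the enol ether oxygen, whereas the C1 ester on the methoxy-bearing carbon is inductively activated and cross-conjugated, so hydroxide should attack there; the carboxylate formed protects the molecule against a second hydrolysis.

Step 3
Reactants: 3 (2Z)-2,4-dimethoxy-4-oxobut-2-enoic acid
Product: 5 methyl (2Z)-5-diazo-3-methoxy-4-oxopent-2-enoate, via mixed carbonic anhydride 4 (not isolated)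
Conditions: iBuOCOCl (1.05 equiv), Et3N (1.05 equiv), THF, –15 °C; then CH2N2 (about 2 equiv) in Et2O, –15 → 0 °C; AcOH quench
Reagents that add atoms: diazomethane, C=[N+]=[N-]
Why: Acylation of diazomethane by a mixed anhydride (first stage of an Arndt–Eistert sequence); no HCl is formed, the alkyl carbonate leaving group takes up the proton, so only a small excess of diazomethane and a short contact time are needed, which should hold back dipolar cycloaddition to the donor-substituted double bond; the trans arrangement of acid and ester rules out a cyclic anhydride.

Step 4
Reactants: 6 2-chloro-1,1-dimethoxyethane (chloroacetaldehyde dimethyl acetal); 7 1-bromo-3-methylbut-2-ene (prenyl bromide)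
Product: 9 1-methoxy-5-methylhex-4-en-1-yne, via sodium methoxyacetylide 8 (not isolated)
Conditions: NaNH2 (3.0 equiv), liquid NH3, –33 °C; then 7 in Et2O, –33 °C; solid NH4Cl, careful distillation
Reagents that add atoms: none
Why: Twofold elimination from the chloroacetal (loss of methanol, then of HCl) gives methoxyacetylene, which the third equivalent of amide deprotonates; SN2 alkylation of the acetylide at the primary allylic bromide is the standard preparation of 1-alkoxy-1-alkynes, and exact stoichiometry of base avoids isomerisation of the skipped enyne.

Step 5
Reactants: 5 methyl (2Z)-5-diazo-3-methoxy-4-oxopent-2-enoate; 9 1-methoxy-5-methylhex-4-en-1-yne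
Product: 14 methyl 2-hydroxy-4,6-dimethoxy-3-(3-methylbut-2-enyl)benzoate, via vinylketene 10 (not isolated), via vinylcyclobutenone 11 (not isolated), via dienylketene 12 (not isolated), via cyclohexadienone 13 (not isolated)
Conditions: 5 (1.0 equiv), 9 (1.5 equiv), degassed ClCH2CH2Cl (0.2 M), hν (365 nm), 20 °C; then 80 °C in the dark
Reagents that add atoms: none
Why: Excitation of the diazo ketone expels dinitrogen with 1,2-shift of the 1-methoxyalkenyl group (Wolff rearrangement, forming C5–C6) and gives vinylketene 10. The electrophilic ketene carbon bonds to the nucleophilic, prenyl-bearing carbon of the ynol ether and the ketene CH to the methoxy-bearing carbon ([2+2] cycloaddition, C8–C8a and C6–C7), giving 4-vinylcyclobutenone 11. Under light or on warming 11 opens by 4π electrocyclisation to dienylketene 12, which closes ring A by thermal disrotatory 6π electrocyclisation between the ketene carbon and the ester-bearing terminus (C4a–C8a), and cyclohexadienone 13 enolises to phenol 14. The closest known reaction type is the Danheiser benzannulation in its photochemical Wolff variant, which is established for alkoxyalkynes and gives resorcinol monoethers with the alkoxy group meta to the new hydroxyl. No stereocentre remains in 14; the sp3 carbons of 11 and 13 are transient. The regioselectivity needed is prenyl ortho and methoxy meta to the phenol, and the donor polarisation of the ynol ether secures it. The ketene must also choose the alkyne over the prenyl alkene, which the much higher nucleophilicity of the ynol ether ensures, and the Z geometry of 5 keeps the ester trans to the ketene arm, so that lactonisation by oxa-6π closure cannot occur and the ester points outward in the ring closure. The methoxy ynol ether has no β-hydrogen in its alkyl group, so the thermal retro-ene loss of an alkene that limits higher alkoxyalkynes is excluded during the heating phase.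

Step 6
Reactants: 14 methyl 2-hydroxy-4,6-dimethoxy-3-(3-methylbut-2-enyl)benzoate
Product: 15 methyl 2-[tert-butyl(dimethyl)silyl]oxy-4,6-dimethoxy-3-(3-methylbut-2-enyl)benzoate
Conditions: TBSOTf (1.3 equiv), 2,6-lutidine, CH2Cl2, 0 → 20 °C
Reagents that add atoms: tert-butyldimethylsilyl trifluoromethanesulfonate, CC(C)(C)[Si](C)(C)OS(=O)(=O)C(F)(F)F
Why: Silylation of the hindered, hydrogen-bonded phenol with the reactive silyl triflate and a non-nucleophilic base; the silyl ether prevents phenoxide formation, which would deactivate the ester in step 9, and is later removed without acid.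

Step 7
Reactants: 16 2-bromo-1-(4-hydroxyphenyl)ethanone (2-bromo-4'-hydroxyacetophenone)
Product: 17 2-hydroxy-1-(4-hydroxyphenyl)ethanone
Conditions: HCO2Na (3 equiv), EtOH/H2O, reflux
Reagents that add atoms: sodium formate, [Na+].[O-]C=O
Why: SN2 displacement of the phenacyl bromide by formate followed by solvolysis of the formate ester in the same pot; formate is too weak a base to generate the phenoxide, so intermolecular O-alkylation of the phenol should not compete.

Step 8
Reactants: 17 2-hydroxy-1-(4-hydroxyphenyl)ethanone
Product: 18 2-(methoxymethoxy)-1-[4-(methoxymethoxy)phenyl]ethanone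
Conditions: MOMCl (2.5 equiv), iPr2NEt (3 equiv), CH2Cl2, 0 → 20 °C
Reagents that add atoms: chloromethyl methyl ether, COCCl
Why: Standard acetal protection of the phenol and the primary alcohol; both acetals are stable to the strong base of step 9 and fall together in the final acid step.

Step 9
Reactants: 15 methyl 2-[tert-butyl(dimethyl)silyl]oxy-4,6-dimethoxy-3-(3-methylbut-2-enyl)benzoate; 18 2-(methoxymethoxy)-1-[4-(methoxymethoxy)phenyl]ethanone
Product: 20 1-[2-[tert-butyl(dimethyl)silyl]oxy-4,6-dimethoxy-3-(3-methylbut-2-enyl)phenyl]-2-(methoxymethoxy)-3-[4-(methoxymethoxy)phenyl]propane-1,3-dione, via lithium enolate 19 (not isolated)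
Conditions: 18 (1.5 equiv), LiN(SiMe3)2 (3.0 equiv), THF, –78 °C; then 15, –78 → 20 °C (40 °C if needed); aq. NH4Cl
Reagents that add atoms: none
Why: Crossed Claisen condensation: the chelated Z-enolate 19 of the α-alkoxy ketone attacks the only ester present, which cannot enolise, and the excess base converts 20 into its stabilised enolate and drives the equilibrium; the new C3 centre is racemic and enolisable and disappears in step 10.

Step 10
Reactants: 20 1-[2-[tert-butyl(dimethyl)silyl]oxy-4,6-dimethoxy-3-(3-methylbut-2-enyl)phenyl]-2-(methoxymethoxy)-3-[4-(methoxymethoxy)phenyl]propane-1,3-dione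
Product: 23 5,7-dimethoxy-3-(methoxymethoxy)-2-[4-(methoxymethoxy)phenyl]-8-(3-methylbut-2-enyl)chromen-4-one, via free phenol diketone 21 (not isolated), via cyclic hemiketal 22 (not isolated)
Conditions: Bu4NF/AcOH (1:1, 1.2 equiv), THF, 0 → 20 °C; then TsOH·H2O (10 mol %), toluene, 50 °C
Reagents that add atoms: none
Why: Buffered fluoride cleaves the aryl silyl ether; phenol 21 adds to the ring B ketone to give the six-membered hemiketal 22, and acid-catalysed dehydration gives the pyranone (the usual cyclodehydration of o-hydroxyaryl 1,3-diketones to flavones); the phenol is tied up as hemiketal before acid is added, and catalytic acid in an aprotic solvent should spare the acetals and the prenyl group.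

Step 11
Reactants: 23 5,7-dimethoxy-3-(methoxymethoxy)-2-[4-(methoxymethoxy)phenyl]-8-(3-methylbut-2-enyl)chromen-4-one
Product: 24 5-hydroxy-7-methoxy-3-(methoxymethoxy)-2-[4-(methoxymethoxy)phenyl]-8-(3-methylbut-2-enyl)chromen-4-one
Conditions: MgI2·OEt2 (3 equiv), THF, 60 °C; then dilute aq. HCl, 0 °C
Reagents that add atoms: none
Why: Chelation-directed demethylation: magnesium bridges the C4 carbonyl and the peri C5 methoxy oxygen, which activates that methyl group for SN2 attack by iodide, while the unchelated C7 ether and the alkene are left alone; this selective cleavage of ethers ortho or peri to a carbonyl is known for prenylated aryl ketones and flavones.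

Step 12
Reactants: 24 5-hydroxy-7-methoxy-3-(methoxymethoxy)-2-[4-(methoxymethoxy)phenyl]-8-(3-methylbut-2-enyl)chromen-4-one
Product: 25 isoanhydroicaritin, 3,5-dihydroxy-2-(4-hydroxyphenyl)-7-methoxy-8-(3-methylbut-2-enyl)chromen-4-one
Conditions: 3 M aq. HCl, MeOH, 50 °C, short reaction time
Reagents that add atoms: none
Why: Acid-catalysed acetal exchange transfers both methoxymethyl groups to methanol; no phenol is ortho to the prenyl group in 24 or 25, so chroman formation is impossible and only Markovnikov addition to the alkene has to be avoided by moderate temperature and time.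

## Compound list

1 | dimethyl but-2-ynedioate (dimethyl acetylenedicarboxylate) | COC(=O)C#CC(=O)OC | starting material
2 | dimethyl (2Z)-2-methoxybut-2-enedioate | COC(=O)/C=C(\OC)C(=O)OC | intermediate
3 | (2Z)-2,4-dimethoxy-4-oxobut-2-enoic acid | COC(=O)/C=C(\OC)C(=O)O | intermediate
4 | (2Z)-2,4-dimethoxy-4-oxobut-2-enoic 2-methylpropyl carbonic anhydride (not isolated) | COC(=O)/C=C(\OC)C(=O)OC(=O)OCC(C)C | intermediate
5 | methyl (2Z)-5-diazo-3-methoxy-4-oxopent-2-enoate | COC(=O)/C=C(\OC)C(=O)C=[N+]=[N-] | intermediate
6 | 2-chloro-1,1-dimethoxyethane (chloroacetaldehyde dimethyl acetal) | COC(CCl)OC | starting material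
7 | 1-bromo-3-methylbut-2-ene (prenyl bromide) | CC(C)=CCBr | starting material
8 | sodium methoxyacetylide (not isolated) | [Na+].[C-]#COC | intermediate
9 | 1-methoxy-5-methylhex-4-en-1-yne | COC#CCC=C(C)C | intermediate
10 | methyl (2Z)-3-methoxy-5-oxopenta-2,4-dienoate (vinylketene, not isolated) | COC(=O)/C=C(\OC)C=C=O | intermediate
11 | methyl (2Z)-3-methoxy-3-[2-methoxy-3-(3-methylbut-2-enyl)-4-oxocyclobut-2-en-1-yl]prop-2-enoate (racemic, not isolated) | COC(=O)/C=C(\OC)C1C(OC)=C(CC=C(C)C)C1=O | intermediate
12 | methyl (2Z,4E)-3,5-dimethoxy-6-(3-methylbut-2-enyl)-7-oxohepta-2,4,6-trienoate (dienylketene, not isolated) | COC(=O)/C=C(\OC)/C=C(/OC)\C(CC=C(C)C)=C=O | intermediate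
13 | methyl 2,4-dimethoxy-5-(3-methylbut-2-enyl)-6-oxocyclohexa-2,4-diene-1-carboxylate (racemic, not isolated) | COC(=O)C1C(OC)=CC(OC)=C(CC=C(C)C)C1=O | intermediate
14 | methyl 2-hydroxy-4,6-dimethoxy-3-(3-methylbut-2-enyl)benzoate | COC(=O)c1c(O)c(CC=C(C)C)c(OC)cc1OC | intermediate
15 | methyl 2-[tert-butyl(dimethyl)silyl]oxy-4,6-dimethoxy-3-(3-methylbut-2-enyl)benzoate | COC(=O)c1c(O[Si](C)(C)C(C)(C)C)c(CC=C(C)C)c(OC)cc1OC | intermediate
16 | 2-bromo-1-(4-hydroxyphenyl)ethanone (2-bromo-4'-hydroxyacetophenone) | O=C(CBr)c1ccc(O)cc1 | starting material
17 | 2-hydroxy-1-(4-hydroxyphenyl)ethanone | O=C(CO)c1ccc(O)cc1 | intermediate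
18 | 2-(methoxymethoxy)-1-[4-(methoxymethoxy)phenyl]ethanone | COCOCC(=O)c1ccc(OCOC)cc1 | intermediate
19 | lithium (Z)-2-(methoxymethoxy)-1-[4-(methoxymethoxy)phenyl]ethenolate (not isolated) | [Li+].[O-]/C(=C\OCOC)c1ccc(OCOC)cc1 | intermediate
20 | 1-[2-[tert-butyl(dimethyl)silyl]oxy-4,6-dimethoxy-3-(3-methylbut-2-enyl)phenyl]-2-(methoxymethoxy)-3-[4-(methoxymethoxy)phenyl]propane-1,3-dione (racemic, enolisable) | COCOc1ccc(C(=O)C(OCOC)C(=O)c2c(OC)cc(OC)c(CC=C(C)C)c2O[Si](C)(C)C(C)(C)C)cc1 | intermediate
21 | 1-[2-hydroxy-4,6-dimethoxy-3-(3-methylbut-2-enyl)phenyl]-2-(methoxymethoxy)-3-[4-(methoxymethoxy)phenyl]propane-1,3-dione (racemic, not isolated) | COCOc1ccc(C(=O)C(OCOC)C(=O)c2c(OC)cc(OC)c(CC=C(C)C)c2O)cc1 | intermediate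
22 | 2-hydroxy-5,7-dimethoxy-3-(methoxymethoxy)-2-[4-(methoxymethoxy)phenyl]-8-(3-methylbut-2-enyl)-2,3-dihydrochromen-4-one (diastereomer mixture, not isolated) | COCOc1ccc(C2(O)Oc3c(CC=C(C)C)c(OC)cc(OC)c3C(=O)C2OCOC)cc1 | intermediate
23 | 5,7-dimethoxy-3-(methoxymethoxy)-2-[4-(methoxymethoxy)phenyl]-8-(3-methylbut-2-enyl)chromen-4-one | COCOc1ccc(-c2oc3c(CC=C(C)C)c(OC)cc(OC)c3c(=O)c2OCOC)cc1 | intermediate
24 | 5-hydroxy-7-methoxy-3-(methoxymethoxy)-2-[4-(methoxymethoxy)phenyl]-8-(3-methylbut-2-enyl)chromen-4-one | COCOc1ccc(-c2oc3c(CC=C(C)C)c(OC)cc(O)c3c(=O)c2OCOC)cc1 | intermediate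
25 | isoanhydroicaritin, 3,5-dihydroxy-2-(4-hydroxyphenyl)-7-methoxy-8-(3-methylbut-2-enyl)chromen-4-one | COc1cc(O)c2c(=O)c(O)c(-c3ccc(O)cc3)oc2c1CC=C(C)C | target

## Step count and least certain steps

Total: 12 steps. Longest linear sequence: 9 steps (steps 1, 2, 3, 5, 6, 9, 10, 11, 12); steps 4, 7 and 8 are side branches.

**Step 5 (key step).** The most likely failure is photochemical isomerisation of the enol ether double bond of 5 or 10, after which the ester carbonyl lies cis to the ketene and captures it by oxa-6π closure. The other likely failure is that the vinylketene dimerises or closes to a cyclobutenone faster than it meets the ynol ether. Both divert the ketene before the [2+2] step. The fallback builds the same benzoate by directed metalation instead of annulation; it sets out from prenyl bromide 7 and comes back to the route at 14. Purchased 3,5-dimethoxyphenol F1 is converted with MOMCl and iPr2NEt into 1,3-dimethoxy-5-(methoxymethoxy)benzene F2. Lithiation with n-BuLi/TMEDA occurs at the position between the acetal and a methoxy group; transmetalation with CuBr·SMe2 and alkylation with 7 should give 1,5-dimethoxy-3-(methoxymethoxy)-2-(3-methylbut-2-enyl)benzene F3. A second lithiation at the remaining position next to the acetal oxygen and quenching with ClCO2Me gives methyl 4,6-dimethoxy-2-(methoxymethoxy)-3-(3-methylbut-2-enyl)benzoate F4. Brief treatment with catalytic HCl in MeOH at 20 °C removes the acetal and gives 14.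

**Step 9.** Addition of the enolate to the ester carbonyl may be too slow, because both ortho positions are occupied and the silyl ether is bulky. Self-condensation of the ketone or silyl transfer to the enolate would then take over. The fallback replaces the ester by an aldehyde; it sets out from 15 and comes back at 20. Reduction with iBu2AlH (CH2Cl2, –78 → 0 °C) gives [2-[tert-butyl(dimethyl)silyl]oxy-4,6-dimethoxy-3-(3-methylbut-2-enyl)phenyl]methanol F5, and MnO2 oxidises it to 2-[tert-butyl(dimethyl)silyl]oxy-4,6-dimethoxy-3-(3-methylbut-2-enyl)benzaldehyde F6. Aldol addition of enolate 19 at –78 °C with a cold quench gives 3-[2-[tert-butyl(dimethyl)silyl]oxy-4,6-dimethoxy-3-(3-methylbut-2-enyl)phenyl]-3-hydroxy-2-(methoxymethoxy)-1-[4-(methoxymethoxy)phenyl]propan-1-one F7 as a diastereomer mixture. Dess–Martin oxidation with NaHCO3 buffer then gives 20.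

**Step 3.** Diazomethane may add as a 1,3-dipole to the acceptor-substituted double bond (pyrazoline formation) in competition with acylation, before or after the diazo ketone has formed. The fallback is a detrifluoroacetylative diazo transfer, which uses no diazomethane; it sets out from 3 and comes back at 5. Oxalyl chloride with catalytic DMF gives methyl (2Z)-4-chloro-3-methoxy-4-oxobut-2-enoate F8. Negishi acylation with MeZnCl and catalytic Pd(PPh3)4 (zerovalent palladium) in THF at 0 °C gives methyl (2Z)-3-methoxy-4-oxopent-2-enoate F9. Its lithium enolate (LiN(SiMe3)2, THF, –78 °C) is acylated with CF3CO2CH2CF3 to give methyl (2Z)-7,7,7-trifluoro-3-methoxy-4,6-dioxohept-2-enoate F10. Treatment with MsN3, Et3N and H2O in MeCN transfers the diazo group with loss of the trifluoroacetyl group and gives 5.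

**Step 2.** Hydroxide may add to the enol ether carbon and expel the methoxy group by addition–elimination, or hydrolysis may continue to the second ester. The fallback changes the bond that is broken: 2 is heated with LiI in EtOAc or pyridine, so that iodide attacks the ester methyl group by SN2 (alkyl–oxygen cleavage). The carboxylate on the methoxy-bearing carbon belongs to the stronger acid and is the better leaving group, so the same ester should be cleaved without any nucleophile adding to the double bond. It sets out from 2 and comes back at 3 after acidification; no new compound is formed.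

**Step 4.** Excess amide may isomerise the skipped enyne through its doubly activated CH2 group, and methoxyacetylene or the volatile product may be lost on work-up. The fallback generates the acetylide without amide base or ammonia; it sets out from 7 and comes back at 9. Trichloroethylene and KOMe give (E)-1,2-dichloro-1-methoxyethene F11. Two equivalents of n-BuLi in THF (–78 → –40 °C) convert it by elimination and chlorine–lithium exchange into lithium methoxyacetylide F12, which is alkylated with 7 in THF/DMPU to give 9.

**Step 11.** The Lewis acid may also cleave the acetals, above all the one on O3 beside the carbonyl. Magnesium is then drawn into the O3/C4 chelate, and demethylation stalls or gives mixtures. The fallback reverses the order of the last two steps; it sets out from 23 and comes back at the target 25. Aqueous HCl in MeOH first removes both acetals to give 3-hydroxy-2-(4-hydroxyphenyl)-5,7-dimethoxy-8-(3-methylbut-2-enyl)chromen-4-one F13. This is then treated with a larger excess of MgI2·OEt2 in THF at 60 °C, so that the hydroxyls are present as magnesium salts from the start and the C5 ether is cleaved on a defined substrate.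

## Further compounds

F1 | step 5 | 3,5-dimethoxyphenol | COc1cc(O)cc(OC)c1
F2 | step 5 | 1,3-dimethoxy-5-(methoxymethoxy)benzene | COCOc1cc(OC)cc(OC)c1
F3 | step 5 | 1,5-dimethoxy-3-(methoxymethoxy)-2-(3-methylbut-2-enyl)benzene | COCOc1cc(OC)cc(OC)c1CC=C(C)C
F4 | step 5 | methyl 4,6-dimethoxy-2-(methoxymethoxy)-3-(3-methylbut-2-enyl)benzoate | COCOc1c(CC=C(C)C)c(OC)cc(OC)c1C(=O)OC
F5 | step 9 | [2-[tert-butyl(dimethyl)silyl]oxy-4,6-dimethoxy-3-(3-methylbut-2-enyl)phenyl]methanol | OCc1c(O[Si](C)(C)C(C)(C)C)c(CC=C(C)C)c(OC)cc1OC
F6 | step 9 | 2-[tert-butyl(dimethyl)silyl]oxy-4,6-dimethoxy-3-(3-methylbut-2-enyl)benzaldehyde | O=Cc1c(O[Si](C)(C)C(C)(C)C)c(CC=C(C)C)c(OC)cc1OC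
F7 | step 9 | 3-[2-[tert-butyl(dimethyl)silyl]oxy-4,6-dimethoxy-3-(3-methylbut-2-enyl)phenyl]-3-hydroxy-2-(methoxymethoxy)-1-[4-(methoxymethoxy)phenyl]propan-1-one (mixture of racemic diastereomers) | COCOc1ccc(C(=O)C(OCOC)C(O)c2c(OC)cc(OC)c(CC=C(C)C)c2O[Si](C)(C)C(C)(C)C)cc1
F8 | step 3 | methyl (2Z)-4-chloro-3-methoxy-4-oxobut-2-enoate | COC(=O)/C=C(\OC)C(Cl)=O
F9 | step 3 | methyl (2Z)-3-methoxy-4-oxopent-2-enoate | COC(=O)/C=C(\OC)C(C)=O
F10 | step 3 | methyl (2Z)-7,7,7-trifluoro-3-methoxy-4,6-dioxohept-2-enoate | COC(=O)/C=C(\OC)C(=O)CC(=O)C(F)(F)F
F0 | step 2 | none | none
F11 | step 4 | (E)-1,2-dichloro-1-methoxyethene | CO/C(Cl)=C\Cl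
F12 | step 4 | lithium methoxyacetylide | [Li+].[C-]#COC
F13 | step 11 | 3-hydroxy-2-(4-hydroxyphenyl)-5,7-dimethoxy-8-(3-methylbut-2-enyl)chromen-4-one | COc1cc(OC)c2c(=O)c(O)c(-c3ccc(O)cc3)oc2c1CC=C(C)C
A1 | alternative 1 | 1-[2,4-dimethoxy-6-(methoxymethoxy)-5-(3-methylbut-2-enyl)phenyl]-2-(methoxymethoxy)-3-[4-(methoxymethoxy)phenyl]propane-1,3-dione (racemic, enolisable) | COCOc1ccc(C(=O)C(OCOC)C(=O)c2c(OC)cc(OC)c(CC=C(C)C)c2OCOC)cc1
A2 | alternative 1 | 2-iodo-1,5-dimethoxy-3-(methoxymethoxy)-4-(3-methylbut-2-enyl)benzene | COCOc1c(I)c(OC)cc(OC)c1CC=C(C)C
A3 | alternative 2 | 5,7-dihydroxy-3-(methoxymethoxy)-2-[4-(methoxymethoxy)phenyl]-8-(3-methylbut-2-enyl)chromen-4-one | COCOc1ccc(-c2oc3c(CC=C(C)C)c(O)cc(O)c3c(=O)c2OCOC)cc1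
A4 | alternative 2 | methyl 5-(methoxymethoxy)-6-[4-(methoxymethoxy)phenyl]-2-(4-methylpent-3-enyl)-4-oxopyran-3-carboxylate | COCOc1ccc(-c2oc(CCC=C(C)C)c(C(=O)OC)c(=O)c2OCOC)cc1
A5 | alternative 3 | trans-3-hydroxy-5,7-dimethoxy-2-[4-(methoxymethoxy)phenyl]-8-(3-methylbut-2-enyl)chroman-4-one (racemic, 2R,3R enantiomer drawn) | COCOc1ccc([C@H]2Oc3c(CC=C(C)C)c(OC)cc(OC)c3C(=O)[C@@H]2O)cc1
A6 | alternative 3 | 2-[2-formyl-3,5-dimethoxy-6-(3-methylbut-2-enyl)phenoxy]-2-[4-(methoxymethoxy)phenyl]acetaldehyde (racemic) | COCOc1ccc(C(C=O)Oc2c(C=O)c(OC)cc(OC)c2CC=C(C)C)cc1
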